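Ring B (O1, C2, C3, C4, C4a, C8a) is a 2-heptyl-2,3-dihydro-4H-pyran-4-one. It is disconnected at C2–C3 and O1–C8a into octanal and a diene, C3=C4(OSi)–C4a=C8a(OSi), carried by the finished ring A lactone. One catalytic asymmetric aldol–cyclisation (a formal hetero-Diels–Alder reaction) closes ring B, sets C2 and, by loss of silanol from C8a, regenerates the C4a=C8a enone. The diene is the bis(trimethylsilyl) derivative of a 4-acetyl-3-hydroxy lactone. That lactone is built from (R)-1,2-epoxydodecane (which supplies C6), acetone and an oxalyl unit by epoxide opening, O-oxalylation and Dieckmann ring closure.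

Key step: step 5

Remark: target atoms are numbered O1, C2, C3, C4, C4a, C5, C6, O7, C8, C8a (ring A = lactone, ring B = pyranone); the enol oxygen at C8a is carried as a trimethylsilyl ether because silylation at either oxygen of the chelated enol converges on the same diene.

Step 1
Reactants: 1 (R)-1,2-epoxydodecane; 2 acetone N,N-dimethylhydrazone
Product: 4 (R)-5-hydroxypentadecan-2-one, via hydroxy hydrazone 3 (not isolated)
Conditions: 2, n-BuLi, THF, –78 → 0 °C; 1, 0 °C → rt; H2O quench; then sat. aq. oxalic acid, Et2O, rt
Reagents that add atoms: water, O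
Why: Azaenolate alkylation: the lithiated hydrazone opens the terminal epoxide by SN2 attack at the unsubstituted CH2, so the C–O stereocentre is carried over untouched as (R), and mild acid hydrolysis of the C=N bond then releases the methyl ketone.

Step 2
Reactants: 4 (R)-5-hydroxypentadecan-2-one; 5 ethyl chlorooxoacetate
Product: 6 ethyl (R)-2-oxopentadecan-5-yl oxalate
Conditions: pyridine, DMAP (cat.), CH2Cl2, 0 °C
Reagents that add atoms: none
Why: O-Acylation of a secondary alcohol by an acid chloride under nucleophilic catalysis forms only the O–C(acyl) bond, so the carbinol configuration is retained and the open-chain hydroxy ketone is drained from its hemiketal equilibrium.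

Step 3
Reactants: 6 ethyl (R)-2-oxopentadecan-5-yl oxalate
Product: 7 (R)-4-acetyl-6-decyl-3-hydroxy-5,6-dihydro-2H-pyran-2-one
Conditions: NaH, EtOH (cat.), THF (0.05 M), 0 °C → rt; then 1 M HCl
Reagents that add atoms: none
Why: Dieckmann-type intramolecular Claisen condensation under equilibrating conditions, in which only the internal CH2 enolate of the methyl ketone can reach the terminal ester carbonyl of the oxalate through a six-membered transition state (6-exo-trig; the CH3 enolate would need an eight-membered ring), as when 6-oxoheptanoates and 7-oxooctanoates cyclise to 2-acetylcycloalkanones, and irreversible deprotonation of the acidic enol product by NaH pulls the reaction over without involving the stereocentre.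

Step 4
Reactants: 7 (R)-4-acetyl-6-decyl-3-hydroxy-5,6-dihydro-2H-pyran-2-one
Product: 8 (R)-6-decyl-3-(trimethylsilyloxy)-4-[1-(trimethylsilyloxy)vinyl]-5,6-dihydro-2H-pyran-2-one
Conditions: TMSOTf (2.5 equiv), Et3N (3.5 equiv), Et2O, 0 °C → rt; pentane, filtration under Ar, used crude
Reagents that add atoms: trimethylsilyl trifluoromethanesulfonate, C[Si](C)(C)OS(=O)(=O)C(F)(F)F
Why: Soft enolisation with a silyl triflate and a tertiary amine: the acidic enol OH is silylated first and the silyl-activated acetyl group is then deprotonated at CH3 (the only position whose deprotonation is conjugated with the activated carbonyl), so a single bis-silyl diene should result with no stereocentre touched.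

Step 5
Reactants: 8 (R)-6-decyl-3-(trimethylsilyloxy)-4-[1-(trimethylsilyloxy)vinyl]-5,6-dihydro-2H-pyran-2-one; 9 octanal
Product: 11 (2S,6R)-6-decyl-2-heptyl-2,3,5,6-tetrahydropyrano[3,4-b]pyran-4,8-dione, via silyl aldol 10 (not isolated)
Conditions: Ti(OiPr)4 (10 mol%), (R)-BINOL (10 mol%), 4 Å MS, THF, –78 °C → rt; then TFA, CH2Cl2, 0 °C → rt
Reagents that add atoms: none
Why: The (R)-BINOL–Ti(OiPr)4 complex binds octanal, and the terminal CH2 of the silyl dienol ether (C3) adds to the activated carbonyl with silyl transfer (Mukaiyama aldol), forming C2–C3 and giving 10. TFA then frees the C2 hydroxyl, which adds to C8a of the β-silyloxy enone and expels trimethylsilanol, forming O1–C8a and returning the C4a=C8a double bond without an oxidation step. The closest known chemistry is the Ti–BINOL-catalysed aldol addition of 1-alkoxy-3-silyloxy and 1,3-bis(silyloxy) dienes to aliphatic aldehydes, the former followed by acid cyclisation to 2-alkyl-2,3-dihydro-4H-pyran-4-ones. Ring B closes as a formal [4+2] annulation across C3 and C8a, in practice stepwise with a 6-endo-trig oxa-Michael addition–elimination. C2 is set by the ligand alone, since C6 is too remote to bias it: the (R)-ligand is expected to steer the nucleophile to the Re face of the unbranched aldehyde, which corresponds to 2S. The step needs enantioface control (catalyst), site control (C3 is the only nucleophilic diene terminus and the ring A lactone is not enolised) and a non-epimerising acid stage (short exposure to TFA at low temperature).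

Compound list
1 | (R)-1,2-epoxydodecane | CCCCCCCCCC[C@@H]1CO1 | starting material
2 | acetone N,N-dimethylhydrazone | CC(C)=NN(C)C | starting material
3 | (R)-5-hydroxypentadecan-2-one N,N-dimethylhydrazone | CCCCCCCCCC[C@@H](O)CCC(C)=NN(C)C | intermediate
4 | (R)-5-hydroxypentadecan-2-one | CCCCCCCCCC[C@@H](O)CCC(C)=O | intermediate
5 | ethyl chlorooxoacetate | CCOC(=O)C(Cl)=O | starting material
6 | ethyl (R)-2-oxopentadecan-5-yl oxalate | CCCCCCCCCC[C@@H](OC(=O)C(=O)OCC)CCC(C)=O | intermediate
7 | (R)-4-acetyl-6-decyl-3-hydroxy-5,6-dihydro-2H-pyran-2-one | CCCCCCCCCC[C@@H]1CC(C(C)=O)=C(O)C(=O)O1 | intermediate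
8 | (R)-6-decyl-3-(trimethylsilyloxy)-4-[1-(trimethylsilyloxy)vinyl]-5,6-dihydro-2H-pyran-2-one | CCCCCCCCCC[C@@H]1CC(C(=C)O[Si](C)(C)C)=C(O[Si](C)(C)C)C(=O)O1 | intermediate
9 | octanal | CCCCCCCC=O | starting material
10 | (R)-6-decyl-3-(trimethylsilyloxy)-4-[(S)-3-(trimethylsilyloxy)decanoyl]-5,6-dihydro-2H-pyran-2-one | CCCCCCCCCC[C@@H]1CC(C(=O)C[C@H](CCCCCCC)O[Si](C)(C)C)=C(O[Si](C)(C)C)C(=O)O1 | intermediate
11 | (2S,6R)-6-decyl-2-heptyl-2,3,5,6-tetrahydropyrano[3,4-b]pyran-4,8-dione | CCCCCCCCCC[C@@H]1CC2=C(O[C@@H](CCCCCCC)CC2=O)C(=O)O1 | target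

Total step count: 5. Longest linear sequence: 5 steps (1 → 4 → 6 → 7 → 8 → 11).

Steps most likely to fail

Step 5 (key step). Turnover may stall because the diene terminus is a weak nucleophile and the vinylogous silyl ester can pass silicon to the catalyst. Enantioface selectivity may erode, and C2 may epimerise by β-elimination and re-addition in the acid stage. If the observed sense of induction is opposite, the (S)-ligand is used instead. Fallback: setting out from 7, double deprotonation with LiN(iPr)2 (THF, –78 °C) and addition of 9 at the acetyl terminus (dianion aldol of a β-dicarbonyl compound) should give (6R)-6-decyl-3-hydroxy-4-(3-hydroxydecanoyl)-5,6-dihydro-2H-pyran-2-one F1 as both carbinol epimers. TFA in CH2Cl2 then closes ring B by hemiketalisation at C8a and dehydration, giving 11 together with its C2 epimer (2R,6R)-6-decyl-2-heptyl-2,3,5,6-tetrahydropyrano[3,4-b]pyran-4,8-dione F2. The two are diastereomers and are to be separated by chromatography, so the route is rejoined at 11 at the price of catalyst control.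

Step 3. The Claisen acylation may be mis-directed to the methyl terminus in an intermolecular reaction, or ethoxide may cleave the mixed oxalate before ring closure. Fallback: setting out from 1, the sodium enolate of commercial ethyl 2,4-dioxopentanoate (NaOEt, EtOH, reflux) opens the epoxide at CH2 through its central carbon to give ethyl (5R)-3-acetyl-5-hydroxy-2-oxopentadecanoate F3. This lactonises in the same flask with loss of ethanol and rejoins the route at 7. The approach forms C4–C5 of the lactone instead of C3–C4 (β-dicarbonyl enolate alkylation by an epoxide followed by lactonisation).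

Step 4. Enol silylation of the acetyl group may be incomplete, or silyl groups may be lost by hydrolysis during isolation, leaving a diene too impure for a catalytic step. Fallback: setting out from 7, O-methylation of the acidic enol with TMSCHN2 (MeOH, toluene, 0 °C) should give (R)-4-acetyl-6-decyl-3-methoxy-5,6-dihydro-2H-pyran-2-one F4. Kinetic deprotonation at the acetyl CH3 with LiN(SiMe3)2 and trapping with TMSCl (THF, –78 °C) then gives the more robust (R)-6-decyl-3-methoxy-4-[1-(trimethylsilyloxy)vinyl]-5,6-dihydro-2H-pyran-2-one F5. F5 takes the place of 8 under the conditions of step 5 and reacts with 9 via (R)-6-decyl-3-methoxy-4-[(S)-3-(trimethylsilyloxy)decanoyl]-5,6-dihydro-2H-pyran-2-one F6. Acid cyclisation then expels methanol from C8a and the route is rejoined at 11.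

Further compounds
F1 | step 5 | (6R)-6-decyl-3-hydroxy-4-(3-hydroxydecanoyl)-5,6-dihydro-2H-pyran-2-one (both carbinol epimers) | CCCCCCCCCC[C@@H]1CC(C(=O)CC(O)CCCCCCC)=C(O)C(=O)O1
F2 | step 5 | (2R,6R)-6-decyl-2-heptyl-2,3,5,6-tetrahydropyrano[3,4-b]pyran-4,8-dione | CCCCCCCCCC[C@@H]1CC2=C(O[C@H](CCCCCCC)CC2=O)C(=O)O1
F3 | step 3 | ethyl (5R)-3-acetyl-5-hydroxy-2-oxopentadecanoate | CCCCCCCCCC[C@@H](O)CC(C(C)=O)C(=O)C(=O)OCC
F4 | step 4 | (R)-4-acetyl-6-decyl-3-methoxy-5,6-dihydro-2H-pyran-2-one | CCCCCCCCCC[C@@H]1CC(C(C)=O)=C(OC)C(=O)O1
F5 | step 4 | (R)-6-decyl-3-methoxy-4-[1-(trimethylsilyloxy)vinyl]-5,6-dihydro-2H-pyran-2-one | CCCCCCCCCC[C@@H]1CC(C(=C)O[Si](C)(C)C)=C(OC)C(=O)O1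
F6 | step 4 | (R)-6-decyl-3-methoxy-4-[(S)-3-(trimethylsilyloxy)decanoyl]-5,6-dihydro-2H-pyran-2-one | CCCCCCCCCC[C@@H]1CC(C(=O)C[C@H](CCCCCCC)O[Si](C)(C)C)=C(OC)C(=O)O1
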